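Cuts: once the two MOM ethers are removed, the first cut is the bond between the benzylic CH2 of ring A and its olefin carbon (benzylic bromide + Z-alkenylboron). The second cut is the C=C bond itself (allyl terminus + B-vinyl group, metathesis).
Enabling feature: on ring B the phenolic oxygen at C2 is ortho to C1, which bears the chain. O, C2, C1, the benzylic CH2 and the two olefin carbons are six atoms in a row, and one boron atom between O and the far olefin carbon turns them into a seven-membered 1,2-oxaborepine fused to ring B.
Forward, ring A: a purchased 4-bromo-3,5-dihydroxybenzoate becomes the bis-MOM benzylic bromide (fragment 1). Ring B: a purchased 4-bromo-2,5-dimethoxybenzaldehyde is demethylated next to the formyl group and taken through an ortho-quinone methide to the 2-allylphenol.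
Chain: the phenol is esterified with a vinylboronate and metathesis closes the temporary ring (fragment 2). A Suzuki coupling with fragment 1 then completes the four-carbon link, opens the tether and returns the phenol, and acid finally frees ring A.
Stereochemistry: there is no stereocentre. The Z olefin is imposed by the seven-membered ring and carried through the C-B to C-C exchange with retention.

Key step: step 9

Remark on the chemistry: the four starting materials are taken as catalogue compounds. The butoxy group on boron is a spectator that is shed in the coupling. The two moisture-sensitive boron esters are carried on under argon without chromatography, and each still counts as a step.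

Step 1
Reactants: 1 methyl 4-bromo-3,5-dihydroxybenzoate
Product: 2 methyl 4-bromo-3,5-bis(methoxymethoxy)benzoate
Conditions: MOMCl (2.6 equiv), iPr2NEt (3 equiv), CH2Cl2, 0 °C to rt
Reagents that add atoms: chloromethyl methyl ether (MOMCl), COCCl
Why: Williamson-type O-alkylation (acetal formation) of both acidic bromoresorcinol hydroxyls with the very reactive chloromethyl ether under amine base, which leaves the methyl ester and the aryl bromide alone.

Step 2
Reactants: 2 methyl 4-bromo-3,5-bis(methoxymethoxy)benzoate
Product: 3 [4-bromo-3,5-bis(methoxymethoxy)phenyl]methanol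
Conditions: iBu2AlH (2.5 equiv), CH2Cl2, -78 to 0 °C; aq. potassium sodium tartrate
Reagents that add atoms: none
Why: Hydride reduction of an aromatic ester to the benzylic alcohol with excess iBu2AlH, which at low temperature attacks neither the acetal-type MOM ethers nor the aryl C-Br bond.

Step 3
Reactants: 3 [4-bromo-3,5-bis(methoxymethoxy)phenyl]methanol
Product: 4 2-bromo-5-(bromomethyl)-1,3-bis(methoxymethoxy)benzene (4-bromo-3,5-bis(methoxymethoxy)benzyl bromide, fragment 1)
Conditions: CBr4 (1.2 equiv), PPh3 (1.25 equiv), CH2Cl2, 0 °C
Reagents that add atoms: carbon tetrabromide, BrC(Br)(Br)Br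
Why: Appel reaction, in which bromide displaces the alkoxyphosphonium salt of the primary benzylic alcohol in an SN2 step under nearly neutral conditions that MOM ethers tolerate.

Step 4
Reactants: 5 4-bromo-2,5-dimethoxybenzaldehyde
Product: 6 4-bromo-2-hydroxy-5-methoxybenzaldehyde
Conditions: BCl3 (1.2 equiv, 1 M in CH2Cl2), CH2Cl2, -78 °C to rt; H2O
Reagents that add atoms: none
Why: Chelation-directed aryl methyl ether cleavage, in which BCl3 binds the formyl oxygen and the ortho methoxy oxygen in a six-membered chelate so that chloride dealkylates only that methyl group, while the C5 methoxy group cannot chelate and should survive about one equivalent of reagent.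

Step 5
Reactants: 6 4-bromo-2-hydroxy-5-methoxybenzaldehyde
Product: 7 5-bromo-2-(hydroxymethyl)-4-methoxyphenol
Conditions: NaBH4 (1 equiv), THF/MeOH 4:1, 0 °C; H2O
Reagents that add atoms: none
Why: Borohydride reduction of an aromatic aldehyde, fast at 0 °C and without effect on the aryl bromide or the methyl ether.

Step 6
Reactants: 7 5-bromo-2-(hydroxymethyl)-4-methoxyphenol
Product: 8 2-(acetoxymethyl)-5-bromo-4-methoxyphenyl acetate (the diacetate)
Conditions: Ac2O (3 equiv), DMAP (5 mol %), pyridine, 0 °C to rt
Reagents that add atoms: acetic anhydride, CC(=O)OC(C)=O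
Why: DMAP-catalysed acylation of the phenol and the primary benzylic alcohol, which makes the first a trigger and the second a leaving group for the next step.

Step 7
Reactants: 8 2-(acetoxymethyl)-5-bromo-4-methoxyphenyl acetate; 9 vinylmagnesium bromide
Product: 12 2-allyl-5-bromo-4-methoxyphenol, via bromomagnesium phenoxide 10 (not isolated), via ortho-quinone methide 11 (not isolated)
Conditions: 9 (3.5 equiv, 1 M in THF), THF, -78 to 0 °C; 1 M HCl, 0 °C
Reagents that add atoms: vinylmagnesium bromide (9), C=C[Mg]Br
Why: Anionic generation and conjugate trapping of an ortho-quinone methide, a known way from 2-acetoxybenzyl acetates to ortho-alkylated phenols: the Grignard reagent attacks the more electrophilic aryl acetate first, phenoxide 10 expels the benzylic acetate on warming, and a further equivalent of 9 adds 1,4 to the exocyclic CH2 of 11 with rearomatisation.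

Step 8
Reactants: 12 2-allyl-5-bromo-4-methoxyphenol; 13 dibutyl vinylboronate
Product: 14 butyl 2-allyl-5-bromo-4-methoxyphenyl vinylboronate (mixed aryl butyl ester of vinylboronic acid)
Conditions: 13 (1.0 equiv), toluene, 60 °C, 150 mbar, BuOH/toluene distilled off, argon; used crude
Reagents that add atoms: dibutyl vinylboronate (13), C=CB(OCCCC)OCCCC
Why: Transesterification of a dialkyl boronate, an equilibrium among B-O bonds that is pulled towards the aryl ester by distilling off butan-1-ol as its toluene azeotrope, with one equivalent of 13 so that no free vinylboronate competes later.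

Step 9
Reactants: 14 butyl 2-allyl-5-bromo-4-methoxyphenyl vinylboronate
Product: 15 8-bromo-2-butoxy-7-methoxy-2,5-dihydro-1,2-benzoxaborepine (cyclic alkenylboronate with a cis C3=C4 bond, fragment 2)
Conditions: second-generation Grubbs catalyst (H2IMes)(PCy3)Cl2Ru=CHPh (5 mol %), 1,4-benzoquinone (10 mol %), toluene (0.01 M), 60 °C, argon purge; ethyl vinyl ether, evaporation, no silica
Reagents that add atoms: none
Why: Proposed new method: the benzylidene should initiate at the unhindered allyl CH=CH2 of 14, and the alkylidene so formed should engage the tethered B-vinyl group in a (2+2) cycloaddition, the metallacyclobutane then breaking up into the C3=C4 bond of 15 and Ru=CH2 while the argon stream sweeps out ethene. The closest known reaction type is the boron-tethered ring-closing metathesis of mixed vinylboronic esters of unsaturated aliphatic alcohols to cyclic alkenylboronates; not yet shown is a tether through an aryl (phenol-derived) B-O bond, which exchanges and solvolyses more easily, but since all B-O esters in the flask interconvert and only tethered species can cyclise, ring closure should drain the equilibrium. The single ring formed, O1-B2-C3=C4-C5-C5a-C9a, closes by ring-closing metathesis of two terminal olefins (new bond C3=C4), and the ortho relationship of O and CH2 on ring B holds two ring members and their substituents in one plane, which shortens the effective tether. No stereocentre is created, and the olefin can only be Z, with boron and C5 cis, because a trans double bond does not fit into a benzo-fused seven-membered ring. The selectivities needed are cyclisation over homodimerisation of the allyl group, secured by the tether, by 0.01 M dilution and by the reluctance of vinylboronates to homodimerise, and retention of the allyl double-bond position, secured by 1,4-benzoquinone, which intercepts the ruthenium hydrides that would move it into conjugation. The aryl bromide, the methyl ether and the boron-masked phenol should not react with the carbene.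

Step 10
Reactants: 15 8-bromo-2-butoxy-7-methoxy-2,5-dihydro-1,2-benzoxaborepine; 4 2-bromo-5-(bromomethyl)-1,3-bis(methoxymethoxy)benzene
Product: 17 bis-MOM colpol (5-bromo-2-{(2Z)-4-[4-bromo-3,5-bis(methoxymethoxy)phenyl]but-2-en-1-yl}-4-methoxyphenol), via cyclic boronic half acid 16 (not isolated)
Conditions: Pd(PPh3)4 (5 mol %), K3PO4 (3 equiv), THF/H2O 10:1, 50 °C, 15 (1.2 equiv), 4 added over 3 h by syringe pump
Reagents that add atoms: none
Why: Suzuki-Miyaura coupling of an alkenylboron compound with a benzylic bromide: zerovalent palladium inserts into the benzylic C-Br bond of 4 far faster than into the two ortho-substituted, electron-rich aryl C-Br bonds, the base-activated half acid 16 hands over its alkenyl group with retention, reductive elimination keeps the Z geometry, and slow addition of 4 keeps the catalyst in its zerovalent resting state so that insertion outruns alkylation of the phenoxide that the coupling releases.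

Step 11
Reactants: 17 bis-MOM colpol
Product: 18 colpol (2-bromo-5-[(2Z)-4-(4-bromo-2-hydroxy-5-methoxyphenyl)but-2-en-1-yl]benzene-1,3-diol)
Conditions: conc. aq. HCl (cat.), MeOH, rt
Reagents that add atoms: none
Why: Acid-catalysed acetal exchange (MOM cleavage) with methanol as acceptor, mild enough that the aryl methyl ether, both aryl bromides and the skipped Z olefin should stay as they are.

Compound list
1 | methyl 4-bromo-3,5-dihydroxybenzoate | COC(=O)c1cc(O)c(Br)c(O)c1 | starting material
2 | methyl 4-bromo-3,5-bis(methoxymethoxy)benzoate | COCOc1cc(C(=O)OC)cc(OCOC)c1Br | intermediate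
3 | [4-bromo-3,5-bis(methoxymethoxy)phenyl]methanol | COCOc1cc(CO)cc(OCOC)c1Br | intermediate
4 | 2-bromo-5-(bromomethyl)-1,3-bis(methoxymethoxy)benzene (fragment 1) | COCOc1cc(CBr)cc(OCOC)c1Br | intermediate
5 | 4-bromo-2,5-dimethoxybenzaldehyde | O=Cc1cc(OC)c(Br)cc1OC | starting material
6 | 4-bromo-2-hydroxy-5-methoxybenzaldehyde | O=Cc1cc(OC)c(Br)cc1O | intermediate
7 | 5-bromo-2-(hydroxymethyl)-4-methoxyphenol | OCc1cc(OC)c(Br)cc1O | intermediate
8 | 2-(acetoxymethyl)-5-bromo-4-methoxyphenyl acetate | CC(=O)OCc1cc(OC)c(Br)cc1OC(C)=O | intermediate
9 | vinylmagnesium bromide | C=C[Mg]Br | starting material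
10 | bromomagnesium 2-(acetoxymethyl)-5-bromo-4-methoxyphenoxide | CC(=O)OCc1cc(OC)c(Br)cc1O[Mg]Br | intermediate
11 | 3-bromo-4-methoxy-6-methylidenecyclohexa-2,4-dien-1-one (ortho-quinone methide) | C=C1C=C(OC)C(Br)=CC1=O | intermediate
12 | 2-allyl-5-bromo-4-methoxyphenol | C=CCc1cc(OC)c(Br)cc1O | intermediate
13 | dibutyl vinylboronate | C=CB(OCCCC)OCCCC | starting material
14 | butyl 2-allyl-5-bromo-4-methoxyphenyl vinylboronate | C=CCc1cc(OC)c(Br)cc1OB(OCCCC)C=C | intermediate
15 | 8-bromo-2-butoxy-7-methoxy-2,5-dihydro-1,2-benzoxaborepine, cis C3=C4 (fragment 2) | CCCCOB1/C=C\Cc2cc(OC)c(Br)cc2O1 | intermediate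
16 | 8-bromo-7-methoxy-2,5-dihydro-1,2-benzoxaborepin-2-ol, cis C3=C4 (cyclic boronic half acid) | OB1/C=C\Cc2cc(OC)c(Br)cc2O1 | intermediate
17 | bis-MOM colpol, 5-bromo-2-{(2Z)-4-[4-bromo-3,5-bis(methoxymethoxy)phenyl]but-2-en-1-yl}-4-methoxyphenol | COCOc1cc(C/C=C\Cc2cc(OC)c(Br)cc2O)cc(OCOC)c1Br | intermediate
18 | colpol, 2-bromo-5-[(2Z)-4-(4-bromo-2-hydroxy-5-methoxyphenyl)but-2-en-1-yl]benzene-1,3-diol | COc1cc(C/C=C\Cc2cc(O)c(Br)c(O)c2)c(O)cc1Br | target

Total step count: 11 steps.
Longest linear sequence: 8 steps (5 to 18, steps 4 to 11). The ring A branch (steps 1 to 3) joins at step 10.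

Steps most likely to fail

1. Step 9.
- What may go wrong: the aryl B-O link may redistribute or solvolyse before the ring closes, so that the two olefins meet only intermolecularly. The allyl double bond may migrate into conjugation with ring B, after which metathesis would contract the ring. Turnover at the electron-poor vinylboron terminus may be slow.
- Fallback (known chemistry, catalyst control in place of tether control): it sets out from 12 and comes back to the route at 17. Silylation of 12 (iPr3SiCl, imidazole, DMF) should give (2-allyl-5-bromo-4-methoxyphenoxy)triisopropylsilane F1. F1 is then submitted to kinetically Z-selective cross-metathesis with vinylboronic acid pinacol ester. The catalyst is the molybdenum monoaryloxide pyrrolide alkylidene Mo(NAd)(CHCMe2Ph)(NC4H4)(OHIPT) (Ad = 1-adamantyl, OHIPT = 2,6-bis(2,4,6-triisopropylphenyl)phenoxide), in benzene at 22 °C under reduced pressure. This should give the TIPS-protected Z-alkenyl pinacol boronate F2. Suzuki coupling of F2 with 4 (Pd(PPh3)4, K3PO4, THF/H2O, 60 °C), now without any free phenoxide, should give the TIPS ether of bis-MOM colpol F3. Bu4NF in THF at 0 °C should then release 17.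

2. Step 10.
- What may go wrong: the phenoxide set free as the coupling proceeds may be O-benzylated. The Z-alkenylboron species may protodeboronate in the aqueous base. Metal hydrides from ruthenium residues in the crude boronate may cause double-bond migration or erosion of Z to E.
- Fallback (the tether is removed and the phenol capped before the C-C bond is made, so a purified, neutral boronate is coupled): it sets out from 15 and comes back at 18. Exchange of 15 with pinacol (1.1 equiv, THF, rt) should give the open-chain Z-alkenyl pinacol boronate phenol F4, which can be chromatographed. MOMCl and iPr2NEt in CH2Cl2 should give its MOM ether F5. Suzuki coupling of F5 with 4 (Pd(PPh3)4, K3PO4, THF/H2O, 60 °C) should give tris-MOM colpol F6. The conditions of step 11 should then remove all three MOM groups to give 18.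

3. Step 7.
- What may go wrong: the Grignard reagent may attack the benzylic acetate, which removes the leaving group and returns the salicyl alcohol. The ortho-quinone methide may self-condense if it forms faster than it is trapped.
- Fallback (direct benzylic cross-coupling in place of the quinone methide): it sets out from 6 and comes back at 12. MOMCl and iPr2NEt should give 4-bromo-5-methoxy-2-(methoxymethoxy)benzaldehyde F7. NaBH4 in MeOH should give [4-bromo-5-methoxy-2-(methoxymethoxy)phenyl]methanol F8. CBr4 and PPh3 should give 1-bromo-4-(bromomethyl)-2-methoxy-5-(methoxymethoxy)benzene F9. Copper-catalysed coupling of F9 with 9 (CuI 10 mol %, THF, -20 to 0 °C), a known route from benzylic bromides to allylarenes, should give 1-allyl-4-bromo-5-methoxy-2-(methoxymethoxy)benzene F10. HCl in MeOH at rt should then free the phenol 12.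

Further compounds
F1 | step 9 | (2-allyl-5-bromo-4-methoxyphenoxy)triisopropylsilane | C=CCc1cc(OC)c(Br)cc1O[Si](C(C)C)(C(C)C)C(C)C
F2 | step 9 | TIPS-protected Z-alkenyl pinacol boronate, 2-[(1Z)-3-{4-bromo-5-methoxy-2-[(triisopropylsilyl)oxy]phenyl}prop-1-en-1-yl]-4,4,5,5-tetramethyl-1,3,2-dioxaborolane | CC(C)[Si](Oc1cc(Br)c(OC)cc1C/C=C\B1OC(C)(C)C(C)(C)O1)(C(C)C)C(C)C
F3 | step 9 | TIPS ether of bis-MOM colpol, (5-bromo-2-{(2Z)-4-[4-bromo-3,5-bis(methoxymethoxy)phenyl]but-2-en-1-yl}-4-methoxyphenoxy)triisopropylsilane | COCOc1cc(C/C=C\Cc2cc(OC)c(Br)cc2O[Si](C(C)C)(C(C)C)C(C)C)cc(OCOC)c1Br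
F4 | step 10 | open-chain Z-alkenyl pinacol boronate phenol, 5-bromo-4-methoxy-2-[(2Z)-3-(4,4,5,5-tetramethyl-1,3,2-dioxaborolan-2-yl)prop-2-en-1-yl]phenol | COc1cc(C/C=C\B2OC(C)(C)C(C)(C)O2)c(O)cc1Br
F5 | step 10 | MOM ether of F4, 2-{(1Z)-3-[4-bromo-5-methoxy-2-(methoxymethoxy)phenyl]prop-1-en-1-yl}-4,4,5,5-tetramethyl-1,3,2-dioxaborolane | COCOc1cc(Br)c(OC)cc1C/C=C\B1OC(C)(C)C(C)(C)O1
F6 | step 10 | tris-MOM colpol, 2-bromo-5-{(2Z)-4-[4-bromo-5-methoxy-2-(methoxymethoxy)phenyl]but-2-en-1-yl}-1,3-bis(methoxymethoxy)benzene | COCOc1cc(C/C=C\Cc2cc(OC)c(Br)cc2OCOC)cc(OCOC)c1Br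
F7 | step 7 | 4-bromo-5-methoxy-2-(methoxymethoxy)benzaldehyde | O=Cc1cc(OC)c(Br)cc1OCOC
F8 | step 7 | [4-bromo-5-methoxy-2-(methoxymethoxy)phenyl]methanol | OCc1cc(OC)c(Br)cc1OCOC
F9 | step 7 | 1-bromo-4-(bromomethyl)-2-methoxy-5-(methoxymethoxy)benzene | BrCc1cc(OC)c(Br)cc1OCOC
F10 | step 7 | 1-allyl-4-bromo-5-methoxy-2-(methoxymethoxy)benzene | C=CCc1cc(OC)c(Br)cc1OCOC
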